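# Total synthesis of ferugin (daucane 5–7 bicycle, *p*-hydroxybenzoate at C-4)

**Retrosynthesis**
1. The 4-OH ester comes from late acylation. The exocyclic allylic alcohol comes from isomerising a cycloheptene epoxide.
2. The tertiary alcohol comes from adding *i*Pr to a cyclopentanone. The trans ring-fusion H comes from hydroboration of a ring-fusion alkene, anti to the angular Me.
3. The 7-ring comes from ring-closing metathesis of a cyclopentenyl carbinol carrying allyl on the quaternary carbon and methallyl on the carbinol carbon.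
4. The 5-ring is present from the start: 2-methylcyclopentane-1,3-dione with its quaternary carbon set by ketoreductase desymmetrisation, and a Shapiro reaction installs the carbinol carbon.
5. Ring order: the cyclopentane is formed first (from the dione), then the cycloheptene by RCM.

*Assumption (one line):* a commercial KRED panel contains an enzyme giving the (2S,3S)-hydroxy ketone 4, and the α-pinene antipode for reagent 12 is chosen to give the (S)-carbinol 13.

Hydroazulene numbering used in names: C1–C3 are the five-ring CH2, CH2 and C(OH)iPr carbons, C3a is the ring-fusion CH, C4 is the CH–O carbon, C5 is CH2, C6 is the carbon bearing the exocyclic methylene, C7 is CH–OH, C8 is CH2, and C8a is the quaternary C–CH3.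

---

**Step 1**
Reactants: 1 (2-methylcyclopentane-1,3-dione); 2 (allyl bromide)
Product: 3 (2-allyl-2-methylcyclopentane-1,3-dione)
Conditions: 2, 1 M NaOH (aq), 23 °C, 24 h
Reagents that add atoms: allyl bromide, C=CCBr
Why: C-alkylation of the dione enolate (SN2 on an allylic halide) installs the quaternary carbon as a prochiral, achiral dione.

**Step 2**
Reactants: 3
Product: 4 ((2S,3S)-2-allyl-3-hydroxy-2-methylcyclopentan-1-one)
Conditions: KRED (NADPH-dependent ketoreductase, panel hit), NADP+, glucose, GDH, KPi pH 7, 10% DMSO, 30 °C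
Reagents that add atoms: none (hydride only)
Why: the ketoreductase (an oxidoreductase) reduces only one of the two enantiotopic C=O groups, an asymmetric biocatalytic desymmetrisation that sets the quaternary carbon (C8a) and the carbinol carbon.

**Step 3**
Reactants: 4; 5 (phenyl chlorothionoformate)
Product: 6 (O-phenyl thionocarbonate of 4, same stereochemistry)
Conditions: 5, DMAP, pyridine, CH2Cl2, 0 → 23 °C
Reagents that add atoms: phenyl chlorothionoformate, S=C(Cl)Oc1ccccc1
Why: O-acylation gives the Barton–McCombie radical precursor under mild, non-basic conditions; this avoids retro-aldol of the β-hydroxy ketone.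

**Step 4**
Reactants: 6
Product: 7 ((2R)-2-allyl-2-methylcyclopentan-1-one)
Conditions: Bu3SnH, AIBN, PhMe, 110 °C (slow addition)
Reagents that add atoms: none (H only)
Why: Barton–McCombie deoxygenation removes the C3 oxygen. The quaternary carbon is untouched; its descriptor changes S→R only because the CIP priorities change.

**Step 5**
Reactants: 7; 8 (TsNHNH2)
Product: 9 (tosylhydrazone of 7)
Conditions: 8, MeOH, 23 °C, 12 h
Reagents that add atoms: *p*-toluenesulfonyl hydrazide, Cc1ccc(cc1)S(=O)(=O)NN
Why: condensation gives the Shapiro substrate; the quaternary α-carbon leaves only one enolisable side.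

**Step 6**
Reactants: 9; 10 (DMF)
Product: 11 ((5R)-5-allyl-5-methylcyclopent-1-ene-1-carbaldehyde)
Conditions: n-BuLi (2.5 equiv), TMEDA, THF, −78 → 0 °C; then 10, −78 → 23 °C; aq NH4Cl
Reagents that add atoms: DMF, CN(C)C=O
Why: the Shapiro reaction (dianion, loss of Ts⁻ and N2) gives the vinyllithium regiospecifically at C3a, creating the ring-fusion alkene. Formylation with DMF installs the future C4 carbon.

**Step 7**
Reactants: 11; 12 (B-methallyl-diisopinocampheylborane)
Product: 13 ((1S)-1-[(5R)-5-allyl-5-methylcyclopent-1-en-1-yl]-3-methylbut-3-en-1-ol)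
Conditions: 12, Et2O, −78 °C, 3 h; then NaOH, H2O2, 0 → 23 °C
Reagents that add atoms: (Ipc)2B-methallyl, C=C(C)CB(C1CC2CC(C1C)C2(C)C)C1CC2CC(C1C)C2(C)C (Ipc from α-pinene, antipode chosen as stated above)
Why: Brown asymmetric methallylation proceeds through a chair six-membered TS whose face is dictated by the reagent, so C-4 is set under reagent control and the C5–C6 unit is introduced.

**Step 8**
Reactants: 13
Product: 14 ((4S,8aR)-6,8a-dimethyl-1,2,4,5,8,8a-hexahydroazulen-4-ol)
Conditions: Hoveyda–Grubbs II (10 mol %), PhMe (2 mM), 80 °C, 6 h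
Reagents that add atoms: none (ethylene lost)
Why: ring-closing metathesis of the allyl and methallyl alkenes closes the seven-membered ring with a trisubstituted C6=C7 alkene; the cyclopentene is too hindered to react.

**Step 9**
Reactants: 14; 15 (mCPBA)
Product: 16 (6,7-epoxide of 14, epoxide O syn to the 4-OH)
Conditions: 15 (1.05 equiv), NaHCO3, CH2Cl2, −20 °C
Reagents that add atoms: *m*-chloroperbenzoic acid, OOC(=O)c1cccc(Cl)c1
Why: Henbest-type, OH-directed epoxidation occurs at the more nucleophilic and less hindered C6=C7 alkene, on the face syn to the 4-OH, which gives the required cis 4-O/7-O relationship. The epoxide also masks this alkene during hydroboration.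

**Step 10**
Reactants: 16; 17 (TESCl)
Product: 18 (4-O-triethylsilyl ether of 16)
Conditions: 17, imidazole, DMF, 0 → 23 °C
Reagents that add atoms: chlorotriethylsilane, CC[Si](Cl)(CC)CC
Why: silylation under non-Lewis-acidic conditions leaves the epoxide intact and protects C4–O for the oxidation and organometallic steps.

**Step 11**
Reactants: 18; 19 (hydrogen peroxide, as NaBO3·4H2O)
Product: 20 (3-hydroxy compound, 3a-H trans to 8a-CH3)
Conditions: 9-BBN (3 equiv), THF, 0 → 50 °C; then NaBO3·4H2O, THF/H2O, 23 °C
Reagents that add atoms: hydrogen peroxide (from perborate), OO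
Why: hydroboration–oxidation of the ring-fusion alkene occurs anti to the angular methyl, as in Δ14-steroids, with boron on the less hindered C3 and hydride on C3a; this sets the trans ring fusion, and C3 is oxidised next so its configuration is irrelevant.

**Step 12**
Reactants: 20
Product: 21 (3-ketone)
Conditions: Dess–Martin periodinane, NaHCO3, CH2Cl2, 23 °C
Reagents that add atoms: none
Why: mild buffered oxidation gives the cyclopentanone without epimerising C3a.

**Step 13**
Reactants: 21; 22 (iPrMgCl·LiCl)
Product: 23 (3-hydroxy-3-isopropyl compound)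
Conditions: 22, CeCl3 (anhyd.), THF, −78 °C
Reagents that add atoms: isopropylmagnesium chloride, CC(C)[Mg]Cl
Why: the non-basic organocerium adds to the hindered ketone from the β-face, anti to the adjacent C4 substituent, so the new OH ends α, as in the target.

**Step 14**
Reactants: 23
Product: 24 ((7-hydroxy-6-methylidene) allylic alcohol, 4-OTES)
Conditions: Et2AlTMP (4 equiv), PhMe, 0 → 23 °C
Reagents that add atoms: none
Why: Yamamoto's bulky aluminium amide isomerises the trisubstituted epoxide by syn β-elimination of a methyl H with C6–O cleavage. This gives the exocyclic methylene and keeps oxygen on C7 with its configuration, so the 7-OH stays cis to the 4-O.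

**Step 15**
Reactants: 24; 25 (TBSCl)
Product: 26 (7-O-TBS ether)
Conditions: 25, imidazole, DMF, 40 °C
Reagents that add atoms: tert-butyldimethylsilyl chloride, CC(C)(C)[Si](C)(C)Cl
Why: TBSCl/imidazole silylates the secondary allylic alcohol but not the hindered tertiary alcohol; this differentiates O-7 from O-4.

**Step 16**
Reactants: 26
Product: 27 (free 4-OH, 7-OTBS)
Conditions: PPTS, MeOH/CH2Cl2, 0 → 23 °C
Reagents that add atoms: none
Why: acid-catalysed methanolysis cleaves the TES ether selectively in the presence of the TBS ether.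

**Step 17**
Reactants: 27; 28 (4-(TBSO)benzoic acid)
Product: 29 (4-O-(4-TBSO-benzoate), 7-OTBS)
Conditions: 28, 2,4,6-Cl3C6H2COCl, Et3N, THF; then 27, DMAP, PhMe, 60 °C
Reagents that add atoms: 4-(tert-butyldimethylsilyloxy)benzoic acid, CC(C)(C)[Si](C)(C)Oc1ccc(cc1)C(=O)O
Why: Yamaguchi esterification acylates the hindered secondary alcohol with retention of configuration; the tertiary alcohol is unreactive.

**Step 18**
Reactants: 29
Product: 30 (ferugin)
Conditions: HF·pyridine, THF/pyridine, 0 → 23 °C
Reagents that add atoms: none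
Why: fluoride removes the aryl and C7 TBS ethers without cleaving the aryl ester, releasing the phenol and the allylic alcohol.

---

## Compound list
1 | 2-methylcyclopentane-1,3-dione | CC1C(=O)CCC1=O | starting material
2 | allyl bromide | C=CCBr | starting material
3 | 2-allyl-2-methylcyclopentane-1,3-dione | C=CCC1(C)C(=O)CCC1=O | intermediate
4 | (2S,3S)-2-allyl-3-hydroxy-2-methylcyclopentan-1-one | C=CC[C@@]1(C)[C@@H](O)CCC1=O | intermediate
5 | phenyl chlorothionoformate | S=C(Cl)Oc1ccccc1 | starting material
6 | O-phenyl thionocarbonate of 4 | C=CC[C@@]1(C)[C@@H](OC(=S)Oc2ccccc2)CCC1=O | intermediate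
7 | (2R)-2-allyl-2-methylcyclopentan-1-one | C=CC[C@@]1(C)CCCC1=O | intermediate
8 | *p*-toluenesulfonyl hydrazide | Cc1ccc(cc1)S(=O)(=O)NN | starting material
9 | tosylhydrazone of 7 | C=CC[C@@]1(C)CCCC1=NNS(=O)(=O)c2ccc(C)cc2 | intermediate
10 | N,N-dimethylformamide | CN(C)C=O | starting material
11 | (5R)-5-allyl-5-methylcyclopent-1-ene-1-carbaldehyde | C=CC[C@@]1(C)CCC=C1C=O | intermediate
12 | B-methallyldiisopinocampheylborane | C=C(C)CB(C1CC2CC(C1C)C2(C)C)C1CC2CC(C1C)C2(C)C (pinane stereochemistry not drawn) | starting material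
13 | (1S)-1-[(5R)-5-allyl-5-methylcyclopent-1-en-1-yl]-3-methylbut-3-en-1-ol | C=CC[C@@]1(C)CCC=C1[C@@H](O)CC(C)=C | intermediate
14 | (4S,8aR)-6,8a-dimethyl-1,2,4,5,8,8a-hexahydroazulen-4-ol | C[C@]12CCC=C1[C@@H](O)CC(C)=CC2 | intermediate
15 | *m*-chloroperbenzoic acid | OOC(=O)c1cccc(Cl)c1 | starting material
16 | 6,7-epoxide of 14, O syn to 4-OH | C[C@]12CCC=C1[C@@H](O)C[C@@]3(C)O[C@H]3C2 | intermediate
17 | chlorotriethylsilane | CC[Si](Cl)(CC)CC | starting material
18 | 4-O-TES ether of 16 | C[C@]12CCC=C1[C@@H](O[Si](CC)(CC)CC)C[C@@]3(C)O[C@H]3C2 | intermediate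
19 | hydrogen peroxide | OO | starting material
20 | 3-hydroxy (3a-H trans to 8a-Me) epoxide, 4-OTES | C[C@]12CC[C@@H](O)[C@@H]1[C@@H](O[Si](CC)(CC)CC)C[C@@]3(C)O[C@H]3C2 | intermediate
21 | 3-ketone of 20 | C[C@]12CCC(=O)[C@@H]1[C@@H](O[Si](CC)(CC)CC)C[C@@]3(C)O[C@H]3C2 | intermediate
22 | isopropylmagnesium chloride | CC(C)[Mg]Cl | starting material
23 | 3-hydroxy-3-isopropyl epoxide, 4-OTES | C[C@]12CC[C@@](O)(C(C)C)[C@@H]1[C@@H](O[Si](CC)(CC)CC)C[C@@]3(C)O[C@H]3C2 | intermediate
24 | 7-hydroxy-6-methylidene allylic alcohol, 4-OTES | C[C@]12CC[C@@](O)(C(C)C)[C@@H]1[C@@H](O[Si](CC)(CC)CC)CC(=C)[C@@H](O)C2 | intermediate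
25 | tert-butyldimethylsilyl chloride | CC(C)(C)[Si](C)(C)Cl | starting material
26 | 7-O-TBS, 4-O-TES ether of 24 | C[C@]12CC[C@@](O)(C(C)C)[C@@H]1[C@@H](O[Si](CC)(CC)CC)CC(=C)[C@@H](O[Si](C)(C)C(C)(C)C)C2 | intermediate
27 | 4-OH, 7-OTBS compound | C[C@]12CC[C@@](O)(C(C)C)[C@@H]1[C@@H](O)CC(=C)[C@@H](O[Si](C)(C)C(C)(C)C)C2 | intermediate
28 | 4-(tert-butyldimethylsilyloxy)benzoic acid | CC(C)(C)[Si](C)(C)Oc1ccc(cc1)C(=O)O | starting material
29 | 4-O-(4-TBSO-benzoate), 7-OTBS | C[C@]12CC[C@@](O)(C(C)C)[C@@H]1[C@@H](OC(=O)c3ccc(O[Si](C)(C)C(C)(C)C)cc3)CC(=C)[C@@H](O[Si](C)(C)C(C)(C)C)C2 | intermediate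
30 | ferugin | C=C1C[C@H](OC(=O)c2ccc(O)cc2)[C@@H]2[C@](C)(CC[C@@]2(O)C(C)C)C[C@@H]1O | target

---

**Total step count:** 18.
**Longest linear sequence:** 18 steps, from 1 to 30; all steps are linear and every other reactant is a purchased reagent.

**Three steps most likely to fail**
1. **Step 11 (hydroboration).**
   - Risk: the hindered ring-fusion alkene may react slowly, the epoxide may be reduced by borane, or the face selectivity for the trans fusion may be poor.
   - Fallback: hydroxyl-directed (VO(acac)2/TBHP) epoxidation of the C3=C3a alkene, then Cp2TiCl radical epoxide opening with H-atom transfer (1,4-cyclohexadiene) to put O on C3 and H on C3a.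
2. **Step 9 (epoxidation).**
   - Risk: the diastereoselectivity at C6/C7 sets the C7 configuration and may be low.
   - Fallback: drop the epoxide route; make the exocyclic allylic alcohol by SeO2/TBHP, oxidise it to the α-methylene ketone, and reset C7 by CBS reduction.
3. **Step 8 (RCM).**
   - Risk: closing a trisubstituted cycloheptene next to a quaternary centre and a cyclopentene may stall or give dimers.
   - Fallback: close the ring by intramolecular Nozaki–Hiyama–Kishi coupling of a C7 aldehyde with a 2-bromoallyl group. This forms the seven-membered ring, the exocyclic methylene and the C7 alcohol in one step, so steps 9 and 14 would be dropped.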